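The amounts stand here, with the product readings of the earlier runs and what is asked.

| flask | substrate | reagent | free catalyst | time |
|---|---|---|---|---|
| amber | 0.200 M | 0.200 M | 0.00600 M |  |
| blue | 0.200 M | 0.200 M | 0.00300 M |  |
| red | 0.200 M | 0.600 M | 0.00600 M |  |
| ochre | 0.500 M | 0.500 M | 0.00600 M | 160 min |

| run | time / min | [product] / M |
|---|---|---|
| amber run | 6.4 | 0.0185 |
| amber run | 10 | 0.0300 |
| amber run | 16 | 0.0466 |
| amber run | 25 | 0.0640 |
| amber run | 40 | 0.0891 |
| amber run | 64 | 0.1140 |
| amber run | 100 | 0.1346 |
| amber run | 160 | 0.1530 |
| blue run | 6.4 | 0.0106 |
| blue run | 10 | 0.0157 |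
| blue run | 16 | 0.0248 |
| blue run | 25 | 0.0363 |
| blue run | 40 | 0.0505 |
| blue run | 64 | 0.0673 |
| blue run | 100 | 0.0862 |
| blue run | 160 | 0.1017 |
| red run | 6.4 | 0.0243 |
| red run | 10 | 0.0358 |
| red run | 16 | 0.0507 |
| red run | 25 | 0.0664 |
| red run | 40 | 0.0835 |
| red run | 64 | 0.0951 |
| red run | 100 | 0.1018 |
| red run | 160 | 0.1070 |

(each reading ± 0.001 M)

1. the exponent of [free catalyst] in the starting rate at the charge of the amber run (at the point where two percent of the substrate have become product)
2. the exponent of [reagent] in the starting rate at the charge of the amber run (at the point where two percent of the substrate have become product)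
3. product in the ochre run at 160 min, as a share of the substrate charged

- Overall: substrate + reagent -> product, with free catalyst as catalyst.
- Constant volume, constant temperature.
- What is held in complexes is read along with the free species.
- "The second partner" is reagent.
- An order is taken over about fifteen percent of the charge, up and down.

We work in logarithms, since an exponent is a difference of log10 over a difference of log10. Amber against blue at 10 min, with the catalyst doubled, gives 0.934. But one scatter on the blue reading shifts that by 0.0919, so we check the 16 min pair, which gives 0.910, and we take about 0.9.

For reagent, red over amber at 6.4 min is ρ = 1.31, an exponent of 0.248. The objection is that this is a chord across a reagent charge 3.00 times amber's, while the question sits at amber's reagent. A curve R/(K+R) through ρ gives K = 0.112 M, so the local exponent K/(K+R) is 0.358.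

The ochre yield needs the catalyst's life. Red's readings put its rate 1.12 decades lower between 100 min and 160 min than between 25 min and 40 min. If the rate follows substrate in proportion, red's falling substrate takes 0.117 of these, leaving 1.00 over 97.5 min at about 0.505 M reagent. Reading the loss as pseudo-first-order, we define the decade dose E, the reagent concentration times the minutes that cost active catalyst one power of ten: E = 49.1 M·min.

If ochre uses 0.5 of its reagent by 160 min, its dose is 1.22 E, worth 53.5 min of fresh catalyst. Amber's 64 min is worth 52.0 min and shows 57.0% of its substrate as product. But ochre starts on more reagent than amber, and scaling by our chord exponent puts its fresh minutes at 67.1 min, fewer than the 74.5 min of amber's 100 min reading, which shows 67.3%. Amber, blue and red each start at 0.200 M substrate, against 0.500 M in ochre, so this scaling is unproven. We commit to the middle, 62.1%.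

The forecast gives 0.9, 0.35 and 62%: “By 160 min I expect roughly 62%, allowing for the slow tail and possible product inhibition.”

The flask gives 0.97, 0.36 and 55.0%.

    free catalyst + substrate ⇌ catalyst-substrate complex (4.704 L mol⁻¹ min⁻¹, 0.2340 min⁻¹)
    catalyst-substrate complex + reagent → product + free catalyst (11.28 L mol⁻¹ min⁻¹)
    2 substrate → homo dimer (0.01338 L mol⁻¹ min⁻¹)
    free catalyst + reagent → spent catalyst + reagent (0.05730 L mol⁻¹ min⁻¹)

Ochre's 55.0% lies 7 percentage points below the forecast. Taking away the loss of substrate in pairs to homo dimer moves the readings by 7.4 scatter units, root mean square. With that yield, ochre's dose by 160 min comes to 1.18 E. Now blue against amber, each where product reaches half the substrate charged: their catalyst-minutes, charge times 152 min and 50.1 min, stand at 1.51 to one, and after the decade dose at 1.10 to one.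

The data are simulated for substances that don't exist; noise was put on by code.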